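**Retrosynthetic overview** (atom labels C1–C20 follow ent-kaurane numbering of the target)

1. Feature: on ring A (C1 ketone, C2=C3, C4 gem-dimethyl, C5, C10) the hydroxymethyl C6 on C5 and the lactone methylene C20 on the neighbouring quaternary C10 are cis one-carbon arms, so they are treated as the two remaining carbons of a cis-fused cyclobutene. Cutting C10–C20 and C5–C6 leads to enone ester 5 and acetylene (enone–alkyne [2+2] photocycloaddition); the ester carbon is C9.
2. Ring D (C8, C14, C13, C16, C15) is cut at C13–C16 (aldol); C17 and the C16 configuration come from α-methylenation and exo hydrogenation. Ring C (C8, C9, C11–C14) is cut at C8–C14 (oxidative enolate coupling) and C9–C11 (conjugate addition).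
3. The lactone (C10, C20, O, C7, C8, C9) is cut at C8=C9 (Knoevenagel) and O–C7 (acetoacetylation of the C20 carbinol). The C20 and C6 carbinols come from ozonolysis of the cyclobutene, the C9 aldehyde from the ester.
4. Order of ring formation: ring A (bought) → temporary cyclobutene (step 3) → lactone (step 11) → ring C (step 14) → ring D (step 15).

Key step: step 3

Assumption: the C1 carbinol formed in step 4 is drawn with the hydroxyl cis to the ester (hydride anti to the ester); this centre is removed in step 12, and the other epimer would pass through steps 5 to 12 in the same way.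

**Route**

Step 1
Reactants: 1 4,4-dimethylcyclohexanone; 2 dimethyl carbonate
Product: 3 methyl 5,5-dimethyl-2-oxocyclohexane-1-carboxylate
Conditions: NaH, THF, reflux; then aq. HCl
Reagents that add atoms: none
Why: Claisen-type C-acylation (carbomethoxylation) of the ketone enolate by dimethyl carbonate is driven by deprotonation of the β-keto ester formed; the new centre is enolisable and left undefined.

Step 2
Reactants: 3 methyl 5,5-dimethyl-2-oxocyclohexane-1-carboxylate
Product: 5 methyl 3,3-dimethyl-6-oxocyclohex-1-ene-1-carboxylate, via selenide 4 (not isolated)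
Conditions: PhSeCl, pyridine, CH2Cl2, 0 °C; then 30% H2O2, 0 °C to rt
Reagents that add atoms: none
Why: α-selenenylation of the β-keto ester at the doubly activated carbon and selenoxide syn elimination, which can only run towards the CH2 next to the gem-dimethyl group because the other neighbour is the ketone carbon.

Step 3
Reactants: 5 methyl 3,3-dimethyl-6-oxocyclohex-1-ene-1-carboxylate; 6 acetylene
Product: 7 methyl (1S,6R)-5,5-dimethyl-2-oxobicyclo[4.2.0]oct-7-ene-1-carboxylate
Conditions: hν (366 nm), acetylene-saturated CH2Cl2, (S)-diarylprolinol-derived B-aryl oxazaborolidine activated with AlBr3 (50 mol%), −75 °C, stopped before full conversion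
Reagents that add atoms: none
Why: Proposed new method: the Lewis acid, bound to the ketone oxygen with the ester carbonyl as second contact, red-shifts the enone absorption so that at 366 nm mainly the complex is excited; after intersystem crossing the triplet enone adds acetylene stepwise through a triplet 1,4-diradical that closes after spin inversion. The closest known reactions are the racemic [2+2] photocycloaddition of 2-alkoxycarbonylcyclohex-2-enones with alkynes and the oxazaborolidine–AlBr3-catalysed enantioselective [2+2] photocycloaddition of cyclohexenones with alkenes; acetylene as partner under a chiral Lewis acid is the untested part. The cyclobutene ring (C10, C20, C6, C5) closes by radical recombination within the 1,4-diradical, and a four-membered ring on a cyclohexanone can only be cis-fused. C5 and C10 are thus set relative to each other by the ring fusion (C6 cis to C20, ester trans to C6) and in the absolute sense by the catalyst, whose aryl group should cover one face of the C5=C10 bond so that acetylene enters from the other; the catalyst enantiomer is chosen to give (1S,6R). Only enantioface selectivity is needed, since acetylene is symmetrical and the substrate has no stereocentre; the β-keto ester should secure it by holding the catalyst next to the reacting double bond, and the long wavelength limits further excitation of the β,γ-unsaturated ketone product.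

Step 4
Reactants: 7 methyl (1S,6R)-5,5-dimethyl-2-oxobicyclo[4.2.0]oct-7-ene-1-carboxylate
Product: 8 methyl (1S,2R,6R)-2-hydroxy-5,5-dimethylbicyclo[4.2.0]oct-7-ene-1-carboxylate
Conditions: NaBH4, MeOH, 0 °C
Reagents that add atoms: none
Why: borohydride reduction of the ketone beside the hindered ester removes the β-keto ester before ozonolysis (no deformylation-prone tricarbonyl can arise); hydride is expected anti to the ester (polar Felkin–Anh sense), giving the carbinol cis to the ester.

Step 5
Reactants: 8 methyl (1S,2R,6R)-2-hydroxy-5,5-dimethylbicyclo[4.2.0]oct-7-ene-1-carboxylate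
Product: 10 methyl 2-hydroxy-1,6-bis(hydroxymethyl)-5,5-dimethylcyclohexane-1-carboxylate (hydroxymethyl groups cis; ring hydroxyl cis to the ester), via dialdehyde 9 (not isolated)
Conditions: O3, pyridine, CH2Cl2, −78 °C; then NaBH4, MeOH, −78 to 0 °C
Reagents that add atoms: ozone, [O-][O+]=O
Why: pyridine-promoted ozonolysis of the strained cyclobutene (the only C=C bond) gives the dialdehyde directly, and borohydride reduces both formyl groups in the cold before the enolisable C5 centre can epimerise; C5 and C10 are untouched, so the C6 and C20 arms stay cis.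

Step 6
Reactants: 10 methyl 2-hydroxy-1,6-bis(hydroxymethyl)-5,5-dimethylcyclohexane-1-carboxylate
Product: 11 acetonide of 10 across the C1 and C20 oxygens (2,2-dimethyl-1,3-dioxane fused to ring A; C6 hydroxyl free)
Conditions: 2,2-dimethoxypropane, PPTS (cat.), CH2Cl2, rt
Reagents that add atoms: 2,2-dimethoxypropane, COC(C)(C)OC
Why: thermodynamic acetalisation (acetonide formation) picks the only 1,3-related pair of hydroxyls, C1 and C20, which distinguishes C20 from C6.

Step 7
Reactants: 11 acetonide of 10 across the C1 and C20 oxygens
Product: 12 C6 tert-butyldiphenylsilyl ether of 11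
Conditions: TBDPSCl, imidazole, DMAP (cat.), DMF, 40 °C
Reagents that add atoms: tert-butyl(chloro)diphenylsilane, CC(C)(C)[Si](Cl)(c1ccccc1)c1ccccc1
Why: silylation of the only free hydroxyl with a bulky group that is stable to hydride, acid and base and is kept to the last step.

Step 8
Reactants: 12 C6 tert-butyldiphenylsilyl ether of 11
Product: 13 C9 primary alcohol (ester of 12 reduced to CH2OH)
Conditions: LiAlH4, THF, 0 °C to rt
Reagents that add atoms: none
Why: LiAlH4 reduction of the hindered neopentyl ester to the primary alcohol; acetal and silyl ether are inert to hydride.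

Step 9
Reactants: 13 C9 primary alcohol
Product: 14 C9 aldehyde (acetonide and silyl ether retained)
Conditions: Dess–Martin periodinane, CH2Cl2, rt
Reagents that add atoms: none
Why: Dess–Martin oxidation of the neopentyl alcohol gives an aldehyde on the quaternary C10 that can neither enolise nor epimerise.

Step 10
Reactants: 14 C9 aldehyde
Product: 15 C1,C20-diol C9-aldehyde (C6 silyl ether retained)
Conditions: AcOH/THF/H2O (3:1:1), 45 °C
Reagents that add atoms: none
Why: acid hydrolysis of the acetonide; the primary TBDPS ether withstands aqueous acetic acid and the hydroxyls cannot form a hemiacetal with the geminal aldehyde (four-membered ring).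

Step 11
Reactants: 15 C1,C20-diol C9-aldehyde
Product: 17 spiro α-acetyl-α,β-unsaturated δ-lactone (C20–O–C7(=O)–C8(acetyl)=C9, spiro at C10; C1 hydroxyl free), via acetoacetate 16 (not isolated)
Conditions: diketene, DMAP (cat.), CH2Cl2, −20 °C; then piperidine (cat.), AcOH (cat.), 4 Å MS, rt
Reagents that add atoms: diketene, C=C1CC(=O)O1
Why: DMAP-catalysed acetoacetylation takes the primary C20 hydroxyl in preference to the neopentyl secondary C1 hydroxyl, and intramolecular Knoevenagel condensation of the acetoacetate with the geminal C9 aldehyde closes the six-membered lactone, as in the 3-acetylcoumarin synthesis from salicylaldehydes.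

Step 12
Reactants: 17 spiro α-acetyl-α,β-unsaturated δ-lactone with C1 hydroxyl
Product: 19 ring A enone lactone (C1 ketone, C2=C3), via ketone 18 (not isolated)
Conditions: IBX (4 equiv), 4-methoxypyridine N-oxide, DMSO, rt to 45 °C
Reagents that add atoms: none
Why: IBX oxidises the C1 carbinol to the ketone and then dehydrogenates it through its enol (IBX dehydrogenation of ketones), which can only form towards C2 because C10 is quaternary, while the acetyl group has no β-hydrogen; the resulting enone is non-enolisable (C4 and C10 quaternary).

Step 13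
Reactants: 19 ring A enone lactone
Product: 21 C9 (3-oxobutyl) β-keto lactone, via dioxolane adduct 20 (not isolated)
Conditions: BrMgCH2CH2C(OCH2CH2O)CH3, CuBr·SMe2 (20 mol%), THF, −78 °C; then 1 M HCl, THF, rt
Reagents that add atoms: [2-(2-methyl-1,3-dioxolan-2-yl)ethyl]magnesium bromide, CC1(CC[Mg]Br)OCCO1 (made in the flask from 2-(2-bromoethyl)-2-methyl-1,3-dioxolane, CC1(CCBr)OCCO1, and Mg); water, O
Why: copper-catalysed conjugate addition of the Grignard reagent to the doubly activated alkylidene β-keto lactone (far more electrophilic than the ring A enone, whose C3 is neopentyl) should occur at C9 anti to C5 with its silyloxymethyl arm and past the flat C1 carbonyl, setting C9 with C11 cis to C1; aqueous acid then unmasks the methyl ketone, and C8 remains epimerisable (drawn trans).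

Step 14
Reactants: 21 C9 (3-oxobutyl) β-keto lactone
Product: 22 tricyclic diketone (ring C closed: C13 ketone, acetyl on quaternary C8)
Conditions: lithium diisopropylamide (2.2 equiv), THF, −78 °C; then [Fe(DMF)3Cl2][FeCl4], −78 to 0 °C, high dilution
Reagents that add atoms: none
Why: intramolecular oxidative heterocoupling of two enolates (the stabilised C8 enolate and the kinetic methyl ketone enolate at C14) by a trivalent iron salt, as in oxidative ketone–malonate enolate couplings, forms C8–C14; the chain from C11 can reach the planar C8 only on its own face, so ring C is cis-fused to the lactone and the quaternary C8 is set with C14 cis to C11.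

Step 15
Reactants: 22 tricyclic diketone
Product: 23 17-nor ketol (ring D closed: C13 tertiary alcohol, C15 ketone, C16 methylene)
Conditions: TiCl4, Bu3N, CH2Cl2, −78 to −40 °C; aqueous work-up
Reagents that add atoms: none
Why: titanium-mediated intramolecular aldol addition (soft enolisation with TiCl4 and amine): TiCl4 chelated by the acetyl and lactone carbonyls acidifies the acetyl CH3 (C16), which in the favoured conformer sits axial on ring C over the C13 ketone (the other chair puts the acetyl syn-axial to C5), and the stable titanium aldolate prevents reversal; the C13 configuration is fixed by the bridge.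

Step 16
Reactants: 23 17-nor ketol
Product: 24 16-methylene-15-ketone
Conditions: (CH2O)n, N-methylanilinium trifluoroacetate, THF, 65 °C
Reagents that add atoms: formaldehyde (as paraformaldehyde), C=O
Why: Mannich-type α-methylenation of the ketone; C16 is the only enolisable position, because C8 and C10 are quaternary and the ring A enone cannot enolise, and the bridgehead alcohol cannot dehydrate.

Step 17
Reactants: 24 16-methylene-15-ketone
Product: 25 6-O-tert-butyldiphenylsilyl ether of the target
Conditions: H2 (1 atm), RhCl(PPh3)3 (10 mol%), benzene/EtOH, rt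
Reagents that add atoms: none
Why: homogeneous hydrogenation with RhCl(PPh3)3 should reduce the exocyclic 1,1-disubstituted enone faster than the ring A enone, whose C2=C3 bond is flanked by the quaternary C4; syn delivery of H2 to the exo face of the bicyclo[3.2.1]octane (the face of the one-carbon bridge C14) places H16 exo and the methyl group endo, as in the target.

Step 18
Reactants: 25 6-O-tert-butyldiphenylsilyl ether of the target
Product: 26 target CNP0533761.1
Conditions: HF·pyridine, THF/pyridine, 0 °C to rt
Reagents that add atoms: none
Why: fluoride desilylation under buffered, non-basic conditions spares the β-hydroxy ketone (no retro-aldol), the lactone and the enone.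

**Compound list**

1 | 4,4-dimethylcyclohexanone | CC1(C)CCC(=O)CC1 | starting material
2 | dimethyl carbonate | COC(=O)OC | starting material
3 | methyl 5,5-dimethyl-2-oxocyclohexane-1-carboxylate | COC(=O)C1CC(C)(C)CCC1=O | intermediate
4 | methyl 5,5-dimethyl-2-oxo-1-(phenylselanyl)cyclohexane-1-carboxylate | COC(=O)C1([Se]c2ccccc2)CC(C)(C)CCC1=O | intermediate
5 | methyl 3,3-dimethyl-6-oxocyclohex-1-ene-1-carboxylate | COC(=O)C1=CC(C)(C)CCC1=O | intermediate
6 | acetylene | C#C | starting material
7 | methyl (1S,6R)-5,5-dimethyl-2-oxobicyclo[4.2.0]oct-7-ene-1-carboxylate | COC(=O)[C@@]12C=C[C@@H]1C(C)(C)CCC2=O | intermediate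
8 | methyl (1S,2R,6R)-2-hydroxy-5,5-dimethylbicyclo[4.2.0]oct-7-ene-1-carboxylate | COC(=O)[C@@]12C=C[C@@H]1C(C)(C)CC[C@H]2O | intermediate
9 | methyl 1,6-diformyl-2-hydroxy-5,5-dimethylcyclohexane-1-carboxylate (formyl groups cis) | COC(=O)[C@@]1(C=O)[C@H](C=O)C(C)(C)CC[C@H]1O | intermediate
10 | methyl 2-hydroxy-1,6-bis(hydroxymethyl)-5,5-dimethylcyclohexane-1-carboxylate (hydroxymethyl groups cis) | COC(=O)[C@@]1(CO)[C@H](CO)C(C)(C)CC[C@H]1O | intermediate
11 | C1,C20-acetonide of 10, C6 hydroxyl free | COC(=O)[C@]12COC(C)(C)O[C@@H]1CCC(C)(C)[C@H]2CO | intermediate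
12 | C6 tert-butyldiphenylsilyl ether of 11 | COC(=O)[C@]12COC(C)(C)O[C@@H]1CCC(C)(C)[C@H]2CO[Si](c1ccccc1)(c1ccccc1)C(C)(C)C | intermediate
13 | C9 primary alcohol | OC[C@]12COC(C)(C)O[C@@H]1CCC(C)(C)[C@H]2CO[Si](c1ccccc1)(c1ccccc1)C(C)(C)C | intermediate
14 | C9 aldehyde | O=C[C@]12COC(C)(C)O[C@@H]1CCC(C)(C)[C@H]2CO[Si](c1ccccc1)(c1ccccc1)C(C)(C)C | intermediate
15 | C1,C20-diol C9-aldehyde | O=C[C@]1(CO)[C@H](O)CCC(C)(C)[C@H]1CO[Si](c1ccccc1)(c1ccccc1)C(C)(C)C | intermediate
16 | C20 acetoacetate of 15 | CC(=O)CC(=O)OC[C@@]1(C=O)[C@H](O)CCC(C)(C)[C@H]1CO[Si](c1ccccc1)(c1ccccc1)C(C)(C)C | intermediate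
17 | spiro α-acetyl-α,β-unsaturated δ-lactone with C1 hydroxyl | CC(=O)C1=C[C@]2(COC1=O)[C@H](O)CCC(C)(C)[C@H]2CO[Si](c1ccccc1)(c1ccccc1)C(C)(C)C | intermediate
18 | C1 ketone of 17 (ring A saturated) | CC(=O)C1=C[C@]2(COC1=O)C(=O)CCC(C)(C)[C@H]2CO[Si](c1ccccc1)(c1ccccc1)C(C)(C)C | intermediate
19 | ring A enone lactone | CC(=O)C1=C[C@]2(COC1=O)C(=O)C=CC(C)(C)[C@H]2CO[Si](c1ccccc1)(c1ccccc1)C(C)(C)C | intermediate
20 | C9 adduct with dioxolane-protected 3-oxobutyl chain (C8 drawn trans, epimerisable) | CC(=O)[C@@H]1[C@@H](CCC2(C)OCCO2)[C@]2(COC1=O)C(=O)C=CC(C)(C)[C@H]2CO[Si](c1ccccc1)(c1ccccc1)C(C)(C)C | intermediate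
21 | C9 (3-oxobutyl) β-keto lactone (C8 drawn trans, epimerisable) | CC(=O)[C@@H]1[C@@H](CCC(C)=O)[C@]2(COC1=O)C(=O)C=CC(C)(C)[C@H]2CO[Si](c1ccccc1)(c1ccccc1)C(C)(C)C | intermediate
22 | tricyclic diketone (rings A, lactone and C; acetyl on C8) | CC(=O)[C@]12CC(=O)CC[C@H]1[C@]1(COC2=O)C(=O)C=CC(C)(C)[C@H]1CO[Si](c1ccccc1)(c1ccccc1)C(C)(C)C | intermediate
23 | 17-nor ketol (13-hydroxy-15-ketone, ring D closed) | C1C(=O)[C@]23C[C@@]1(O)CC[C@H]2[C@]1(COC3=O)C(=O)C=CC(C)(C)[C@H]1CO[Si](c1ccccc1)(c1ccccc1)C(C)(C)C | intermediate
24 | 16-methylene-15-ketone | C=C1C(=O)[C@]23C[C@@]1(O)CC[C@H]2[C@]1(COC3=O)C(=O)C=CC(C)(C)[C@H]1CO[Si](c1ccccc1)(c1ccccc1)C(C)(C)C | intermediate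
25 | 6-O-tert-butyldiphenylsilyl ether of the target | C[C@H]1C(=O)[C@]23C[C@@]1(O)CC[C@H]2[C@]1(COC3=O)C(=O)C=CC(C)(C)[C@H]1CO[Si](c1ccccc1)(c1ccccc1)C(C)(C)C | intermediate
26 | CNP0533761.1 | C[C@H]1C(=O)[C@]23C[C@@]1(O)CC[C@H]2[C@]1(COC3=O)C(=O)C=CC(C)(C)[C@H]1CO | target

**Step count**

Total: 18 steps. Longest linear sequence: 18 steps from 4,4-dimethylcyclohexanone.

**Steps most likely to fail**

Step 3 (proposed new method). Enantioface discrimination may be weak because uncomplexed 5 is also excited and reacts without bias. The β,γ-unsaturated ketone product may photoreact further (1,3-acyl shift), and the aluminium Lewis acid may oligomerise acetylene. Fallback, from 5 back to 7: irradiation of 5 at 350 nm in acetylene-saturated CH2Cl2 at −78 °C without Lewis acid is the known racemic enone–alkyne [2+2] photocycloaddition. It should give 7 together with its enantiomer methyl (1R,6S)-5,5-dimethyl-2-oxobicyclo[4.2.0]oct-7-ene-1-carboxylate F1. The racemate is resolved by preparative chromatography on a chiral stationary phase, and the (1S,6R) enantiomer 7 enters step 4.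

Step 14. Oxidation of the dianion may lead to intermolecular coupling, oxygen–carbon coupling or over-oxidation instead of the C8–C14 bond, and proton transfer may move the kinetic enolate from C14 to C12. Fallback, from 19 back to 22: copper-catalysed addition of 3-methylbut-3-enylmagnesium bromide (CuBr·SMe2, THF, −78 °C) to 19 should give, with the same facial preference, the C9 (3-methylbut-3-enyl) β-keto lactone F2. Oxidative free-radical cyclisation with Mn(OAc)3 and Cu(OAc)2 in acetic acid should form the C8 radical, which closes 6-endo onto the terminal CH2 of the 1,1-disubstituted alkene (cis fusion). Oxidation of the tertiary radical by divalent copper should give the C13 exocyclic methylene tricycle F3. Ozonolysis of this electron-rich alkene (O3, CH2Cl2, −78 °C; Me2S) in the presence of the electron-poor ring A enone should deliver 22.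

Step 17. Hydrogenation may continue to the ring A C2=C3 bond if the two enones are not sufficiently different in rate. Fallback, from 24 back to 25: conjugate reduction with [(Ph3P)CuH]6 in wet benzene at rt distinguishes the enones by β-substitution (unsubstituted C17 against the neopentyl C3) rather than by alkene type. Kinetic protonation of the copper enolate on the exo face should give the same endo C16 methyl configuration, that is 25.

**Further compounds**

F1 | step 3 | methyl (1R,6S)-5,5-dimethyl-2-oxobicyclo[4.2.0]oct-7-ene-1-carboxylate (enantiomer of 7) | COC(=O)[C@]12C=C[C@H]1C(C)(C)CCC2=O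
F2 | step 14 | C9 (3-methylbut-3-enyl) β-keto lactone (C8 drawn trans, epimerisable) | CC(=O)[C@@H]1[C@@H](CCC(C)=C)[C@]2(COC1=O)C(=O)C=CC(C)(C)[C@H]2CO[Si](c1ccccc1)(c1ccccc1)C(C)(C)C
F3 | step 14 | C13 exocyclic methylene tricycle (ring C closed, acetyl on C8) | CC(=O)[C@]12CC(=C)CC[C@H]1[C@]1(COC2=O)C(=O)C=CC(C)(C)[C@H]1CO[Si](c1ccccc1)(c1ccccc1)C(C)(C)C
F0 | step 17 | none | none
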